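**Assumption:** Pseudopentafuhalol D is achiral. It has no stereocenters or stereoaxes, so "single enantiomer" is moot and nothing is set or scrambled. All 13 phenols are carried as benzyl (Bn = CH2Ph) ethers and released in the last step.

**Target check.** The target is a linear pentamer A–O–B–O–C–O–D–O–E, with 13 OH and 4 diaryl ether bonds.
- A is 2,4,6-trihydroxyphenyl.
- B is a 1,2-bis(aryloxy)-3,5-dihydroxybenzene (O at A-side C1, C-side C2).
- C is a 1,3-bis(aryloxy)-4,5-dihydroxybenzene.
- D is a 1,2-bis(aryloxy)-3,4,5-trihydroxybenzene with one ring H.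
- E is 3,4,5-trihydroxyphenyl.

**Retrosynthesis**
1. Global debenzylation of the perbenzylated pentamer **19**.
2. Disconnect B2–O–C1 by a proposed Cu-LMCT decarboxylative C–O coupling, giving the hindered phenol **7** (A–O–B) and the acid **18** (C–D–E).
3. Build **18** by Ullmann coupling of the ring-C bromide **16** with the ED-phenol **14**; make **14** from iodide **12** and phenol **10**, followed by MOM removal.
4. Build **7** by SNAr of A-phenol **3** onto fluoroaldehyde **5**, then Baeyer–Villiger (Dakin-type) conversion of CHO to OH, which creates the B2 phenol.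
5. All five benzene rings come from commercial arenes. Ether bonds form in the order D–E, C–D, A–B, then B–C last.

---

**Step 1**
Reactants: 1, 2,4,6-trihydroxybenzaldehyde
Product: 2, 2,4,6-tris(benzyloxy)benzaldehyde
Conditions: BnBr (3.5 equiv), K2CO3, DMF, rt, 16 h
Reagents that add atoms: benzyl bromide, BrCc1ccccc1
Why: Williamson O-benzylation of the three phenols; no stereocenter forms.

**Step 2**
Reactants: 2
Product: 3, 2,4,6-tris(benzyloxy)phenol
Conditions: (i) mCPBA, NaHCO3, CH2Cl2, 0 °C→rt; (ii) K2CO3, MeOH, rt (one pot)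
Reagents that add atoms: mCPBA, OOC(=O)c1cccc(Cl)c1
Why: Baeyer–Villiger/Dakin-type aryl migration on an electron-rich benzaldehyde gives the aryl formate (not isolated), which methanolysis converts to the phenol.

**Step 3**
Reactants: 4, 2,4,6-trifluorobenzaldehyde
Product: 5, 2-fluoro-4,6-bis(benzyloxy)benzaldehyde
Conditions: BnOH (2.0 equiv), NaH (2.1 equiv), THF, 0 °C→rt
Reagents that add atoms: benzyl alcohol, OCc1ccccc1
Why: SNAr occurs first at the CHO-activated para F and then at one ortho F. The third F is deactivated by the two alkoxy donors and stays, leaving the ortho-F-aldehyde needed for the A–B ether.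

**Step 4**
Reactants: 3 (phenol, 1.2 equiv); 5
Product: 6, 2-(2,4,6-tribenzyloxyphenoxy)-4,6-bis(benzyloxy)benzaldehyde
Conditions: Cs2CO3, DMF, 90 °C
Reagents that add atoms: none
Why: SNAr of the hindered phenoxide at the F ortho to CHO. The charge in the Meisenheimer complex is stabilized by the ortho CHO, and the meta-OBn groups do not donate into the attacked carbon; this forms the A–O–B bond.

**Step 5**
Reactants: 6
Product: 7, 2-(2,4,6-tribenzyloxyphenoxy)-3,5-bis(benzyloxy)phenol (B-ring phenol, OH ortho to the O–A)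
Conditions: (i) mCPBA, NaHCO3, CH2Cl2, 0 °C; (ii) K2CO3, MeOH, rt
Reagents that add atoms: mCPBA, OOC(=O)c1cccc(Cl)c1
Why: Baeyer–Villiger/Dakin-type sequence converts CHO to OH at the position that will carry the B2–O–C ether, giving the di-ortho-substituted phenol.

**Step 6**
Reactants: 8, 3,4,5-trihydroxybenzaldehyde
Product: 9, 3,4,5-tris(benzyloxy)benzaldehyde
Conditions: BnBr (3.6 equiv), K2CO3, DMF, 60 °C
Reagents that add atoms: benzyl bromide, BrCc1ccccc1
Why: Williamson O-benzylation.

**Step 7**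
Reactants: 9
Product: 10, 3,4,5-tris(benzyloxy)phenol
Conditions: (i) mCPBA, NaHCO3, CH2Cl2, 0 °C→rt; (ii) K2CO3, MeOH, rt
Reagents that add atoms: mCPBA, OOC(=O)c1cccc(Cl)c1
Why: Baeyer–Villiger/Dakin-type sequence as in Step 2. Phenol 10 is used both as the E-ring nucleophile and as the D-ring precursor.

**Step 8**
Reactants: 10
Product: 11, 1-(methoxymethoxy)-3,4,5-tris(benzyloxy)benzene
Conditions: MOMCl, i-Pr2NEt, CH2Cl2, 0 °C→rt
Reagents that add atoms: chloromethyl methyl ether, ClCOC
Why: MOM protection gives an acid-labile, Ullmann-inert mask that differentiates D1-O from the later D2-O.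

**Step 9**
Reactants: 11
Product: 12, 2-iodo-1-(methoxymethoxy)-3,4,5-tris(benzyloxy)benzene
Conditions: NIS (1.0 equiv), cat. TFA, MeCN, 0 °C→rt
Reagents that add atoms: N-iodosuccinimide, O=C1CCC(=O)N1I
Why: Electrophilic iodination of the activated arene at one of the two equivalent C–H positions, ortho to OMOM, so regiochemistry is set by symmetry; mono-iodination is controlled by stoichiometry.

**Step 10**
Reactants: 12; 10 (1.3 equiv)
Product: 13, ED-MOM diaryl ether (D2–O–E)
Conditions: CuI (10 mol%), picolinic acid (20 mol%), K3PO4, DMSO, 80–90 °C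
Reagents that add atoms: none
Why: Ullmann-type Cu/picolinate C–O coupling, known to tolerate di-ortho-substituted aryl halides; forms the D–O–E bond.

**Step 11**
Reactants: 13
Product: 14, 2-(3,4,5-tris(benzyloxy)phenoxy)-3,4,5-tris(benzyloxy)phenol (ED-phenol)
Conditions: 3 M HCl, THF/MeOH (1:1), 50 °C
Reagents that add atoms: none
Why: Acidolysis of the aryl MOM acetal; aryl benzyl ethers and diaryl ethers are inert.

**Step 12**
Reactants: 15, 3-bromo-4,5-dihydroxybenzaldehyde
Product: 16, 3-bromo-4,5-bis(benzyloxy)benzaldehyde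
Conditions: BnBr (2.4 equiv), K2CO3, DMF, rt
Reagents that add atoms: benzyl bromide, BrCc1ccccc1
Why: Williamson O-benzylation.

**Step 13**
Reactants: 14; 16 (1.2 equiv)
Product: 17, EDC-aldehyde (C5–O–D1 ether)
Conditions: CuI (10 mol%), picolinic acid (20 mol%), K3PO4, DMSO, 90 °C
Reagents that add atoms: none
Why: Ullmann-type Cu/picolinate C–O coupling of an ortho-alkoxy aryl bromide with a mono-ortho-substituted phenol; the aldehyde is inert to these conditions.

**Step 14**
Reactants: 17
Product: 18, 3,4-bis(benzyloxy)-5-[2-(3,4,5-tris(benzyloxy)phenoxy)-3,4,5-tris(benzyloxy)phenoxy]benzoic acid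
Conditions: NaClO2, NaH2PO4, 2-methyl-2-butene, t-BuOH/H2O, rt
Reagents that add atoms: sodium chlorite, [Na+].[O-]Cl=O
Why: Pinnick oxidation; the alkene scavenges HOCl so the electron-rich rings are not chlorinated.

**Step 15 (key step)**
Reactants: 18 (1.0 equiv); 7 (1.5 equiv)
Product: 19, perbenzylated pentamer (B2–O–C1 bond formed, CO2 lost)
Conditions: Cu(OTf)2 (2.2 equiv), 4-MeO-pyridine (4 equiv), Cs2CO3 (1.5 equiv), MeCN, 365 nm LEDs, 35 °C, N2, 16 h
Reagents that add atoms: none
Why: Proposed new method: Cu-LMCT decarboxylative C–O cross-coupling of an electron-rich benzoic acid with a di-ortho-substituted phenol to make a hindered diaryl ether. Irradiating the Cu(II) carboxylate gives ArCO2•, which loses CO2 to give Ar•. Ar• is captured by a Cu(II) phenoxide of 7 to give ArCu(III)(OAr′), and C–O reductive elimination forms the B2–O–C1 bond. The closest known reactions are Cu-LMCT decarboxylative hydroxylation and halogenation of benzoic acids, and Cu(III) C–O reductive elimination in Chan–Lam/Ullmann chemistry. Pre-formed Cu phenoxide and excess phenol should favor the diaryl ether over the aryl benzoate; the bond is unhindered on the acid side, so the steric demand sits on the Cu(III) phenoxide side. No stereocenter is formed.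

**Step 16**
Reactants: 19
Product: 20, Pseudopentafuhalol D
Conditions: H2 (1 atm), Pd(OH)2/C, THF/MeOH (1:1), rt, 24 h; filter under Ar and purify on Sephadex LH-20
Reagents that add atoms: none (H2 adds only H)
Why: Catalytic hydrogenolysis removes all 13 benzyl ethers (13 toluene released); the diaryl ether bonds are inert.

---

**Compound list**

| # | Name | SMILES | Role |
|---|---|---|---|
| 1 | 2,4,6-trihydroxybenzaldehyde | O=Cc1c(O)cc(O)cc1O | starting material |
| 2 | 2,4,6-tris(benzyloxy)benzaldehyde | O=Cc1c(OCc9ccccc9)cc(OCc9ccccc9)cc1OCc9ccccc9 | intermediate |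
| 3 | 2,4,6-tris(benzyloxy)phenol | Oc1c(OCc9ccccc9)cc(OCc9ccccc9)cc1OCc9ccccc9 | intermediate |
| 4 | 2,4,6-trifluorobenzaldehyde | O=Cc1c(F)cc(F)cc1F | starting material |
| 5 | 2-fluoro-4,6-bis(benzyloxy)benzaldehyde | O=Cc1c(F)cc(OCc9ccccc9)cc1OCc9ccccc9 | intermediate |
| 6 | AB-aldehyde | O=Cc1c(Oc2c(OCc9ccccc9)cc(OCc9ccccc9)cc2OCc9ccccc9)cc(OCc9ccccc9)cc1OCc9ccccc9 | intermediate |
| 7 | AB-phenol | Oc1c(Oc2c(OCc9ccccc9)cc(OCc9ccccc9)cc2OCc9ccccc9)cc(OCc9ccccc9)cc1OCc9ccccc9 | intermediate |
| 8 | 3,4,5-trihydroxybenzaldehyde | O=Cc1cc(O)c(O)c(O)c1 | starting material |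
| 9 | 3,4,5-tris(benzyloxy)benzaldehyde | O=Cc1cc(OCc9ccccc9)c(OCc9ccccc9)c(OCc9ccccc9)c1 | intermediate |
| 10 | 3,4,5-tris(benzyloxy)phenol | Oc1cc(OCc9ccccc9)c(OCc9ccccc9)c(OCc9ccccc9)c1 | intermediate |
| 11 | MOM ether of 10 | COCOc1cc(OCc9ccccc9)c(OCc9ccccc9)c(OCc9ccccc9)c1 | intermediate |
| 12 | 2-iodo MOM ether | COCOc1cc(OCc9ccccc9)c(OCc9ccccc9)c(OCc9ccccc9)c1I | intermediate |
| 13 | ED-MOM diaryl ether | COCOc1cc(OCc9ccccc9)c(OCc9ccccc9)c(OCc9ccccc9)c1Oc1cc(OCc9ccccc9)c(OCc9ccccc9)c(OCc9ccccc9)c1 | intermediate |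
| 14 | ED-phenol | Oc1cc(OCc9ccccc9)c(OCc9ccccc9)c(OCc9ccccc9)c1Oc1cc(OCc9ccccc9)c(OCc9ccccc9)c(OCc9ccccc9)c1 | intermediate |
| 15 | 3-bromo-4,5-dihydroxybenzaldehyde | O=Cc1cc(O)c(O)c(Br)c1 | starting material |
| 16 | 3-bromo-4,5-bis(benzyloxy)benzaldehyde | O=Cc1cc(OCc9ccccc9)c(OCc9ccccc9)c(Br)c1 | intermediate |
| 17 | EDC-aldehyde | O=Cc1cc(OCc9ccccc9)c(OCc9ccccc9)c(Oc2cc(OCc9ccccc9)c(OCc9ccccc9)c(OCc9ccccc9)c2Oc2cc(OCc9ccccc9)c(OCc9ccccc9)c(OCc9ccccc9)c2)c1 | intermediate |
| 18 | EDC-carboxylic acid | OC(=O)c1cc(OCc9ccccc9)c(OCc9ccccc9)c(Oc2cc(OCc9ccccc9)c(OCc9ccccc9)c(OCc9ccccc9)c2Oc2cc(OCc9ccccc9)c(OCc9ccccc9)c(OCc9ccccc9)c2)c1 | intermediate |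
| 19 | perbenzylated pentamer | c1(OCc9ccccc9)cc(OCc9ccccc9)cc(OCc9ccccc9)c1Oc2cc(OCc9ccccc9)cc(OCc9ccccc9)c2Oc3cc(OCc9ccccc9)c(OCc9ccccc9)c(Oc4cc(OCc9ccccc9)c(OCc9ccccc9)c(OCc9ccccc9)c4Oc5cc(OCc9ccccc9)c(OCc9ccccc9)c(OCc9ccccc9)c5)c3 | intermediate |
| 20 | Pseudopentafuhalol D (achiral, no stereocenters) | Oc1cc(O)c(Oc2cc(O)cc(O)c2Oc2cc(O)c(O)c(Oc3cc(O)c(O)c(O)c3Oc3cc(O)c(O)c(O)c3)c2)c(O)c1 | target |

---

**Total steps:** 16.
**Longest linear sequence:** 10 steps (8→9→10→11→12→13→14→17→18→19→20, i.e., Steps 6, 7, 8, 9, 10, 11, 13, 14, 15, 16).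

**Three steps most likely to fail**
1. **Step 15 (proposed new step, the Cu-LMCT decarboxylative coupling).** Aryl benzoate formation, oxidative phenol coupling, or arene oxidation by Cu(II) could compete. Fallback, using known chemistry: Cu-LMCT decarboxylative iodination of **18** to the aryl iodide, then Cu/picolinic acid Ullmann (or Ar(TMP)I+ metal-free) O-arylation of **7**.
2. **Step 4 (SNAr of the doubly ortho-substituted phenoxide 3).** Fallback: reverse the polarity. Dibenzylate **1** to 2-hydroxy-4,6-bis(benzyloxy)benzaldehyde, then couple it with 2-iodo-1,3,5-tris(benzyloxy)benzene (from NIS iodination of 1,3,5-tris(benzyloxy)benzene) by CuI/picolinic acid Ullmann coupling, and continue with the Step 5 Baeyer–Villiger sequence.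
3. **Step 16 (removal of 13 benzyl groups from an oxidation-prone polyphenol).** Fallback: Lewis-acid debenzylation with BCl3 and pentamethylbenzene in CH2Cl2 at –78 °C, in place of Pd hydrogenolysis.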